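By the candidate steps, each J in this flask takes one Q and one D, so q + J, both as fractions of the Q charged, stays equal to 1, and D falls by J plus twice Z. Both candidate steps are taken as second order, so dividing one rate by the other removes time and the concentration scale, with d counted in the charge of Q:

D to Z over D to J = ρ d / q

Integrated until d is gone, with e the equivalents of D:

J∞ = 1 − (1 − e(1 − ρ))^(1/(1 − ρ))

| setting | summer | spring | flask |
|---|---|---|---|
| Q | 10 mM | 15 mM | 10 mM |
| D | 1.02 equiv | 1.02 equiv | 1.02 equiv |
| temperature | 0 °C | 6 °C | 0 °C |
| remark | the very flask that is asked about, followed so far | run made earlier |  |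
| time |  |  | 40 min |

| run | time / min | J / % |
|---|---|---|
| summer | 2.00 | 47 |
| summer | 4.00 | 59 |
| summer | 6.00 | 66 |
| summer | 12.0 | 78 |
| summer | 25.0 | 81 |
| spring | 0.417 | 32 |
| spring | 0.833 | 48 |
| spring | 1.50 | 62 |
| spring | 3.00 | 71 |
| spring | 6.00 | 77 |

(each reading ± 1.5 percentage points)

- what is taken out of J is counted as made
- candidate steps: Q + D -> J; 2 D -> Z
- additions bring no volume worth counting

- Friday's: at 40 min take out 90% of the J then present, then wait 80 min
- Thursday's: at 40 min raise the temperature by 10 K, then wait 80 min
- Tuesday's: change nothing and wait 80 min more
- Wednesday's: at 40 min add D, 100% of the amount charged, then wait 80 min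

- J, in percent of the Q first charged, at 40 min
- what to do for the largest gain in J; "none" if nothing gains more than 2 percentage points (Friday's / Thursday's / Tuesday's / Wednesday's / none)
- J present, with what was taken out counted in, in percent of the Q first charged, after Thursday's
- J present, with what was taken out counted in, in percent of the Q first charged, after Tuesday's

I reckoned in a chain. The first summer reading, taken as plain second order, gave k = 0.443 min⁻¹ in units of the charge. Late on q barely moves, so d decays pseudo-first-order:

tail rate = k q = 0.0842 min⁻¹

The rise between the last two readings then put my estimate of d at 1.51% at 25.0 min: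

plateau = 82.5%

At 40 min this gave J = 82.1%.

The weak link was that one rise, which rests on readings of scatter 1.5 percentage points. I reforged it from the spring run, whose amount cancels from ρ, assuming that 6.00 K leaves ρ alone. The same chain gave a spring plateau of 82.1%, so I took the mean:

plateau = 82.3%

J at 40 min = 81.9%

Trial values of 0.250 and 0.333 give plateaus of 85.5% and 81.9%. Interpolating gave ρ = 0.324, the selectivity factor: D lost to Z per D lost to J when d and q stand equal.

By this estimate, waiting, warming or taking out J, which neither candidate step uses, had about 0.43 points to collect, less than the margin, so I expected J near 82.3% after Tuesday's and Thursday's. The fresh dose, scaled by 1 − ρ, still exceeds the Q left, so I chose Wednesday's.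

The forecast gave 83% (81.5% to 84.5%), Wednesday's, 83.5% after Thursday's and 83.6% after Tuesday's, holding that “Fresh D meets the remaining 17% of Q”; its J stood above mine.

The flask gave 83.1%, which is 1.2 points above my reckoning, and Wednesday's gained 17 points against 0.49 points for Tuesday's, with 83.6% after Thursday's and 83.6% after Tuesday's.

    Q + D → J (k = 0.820 M⁻¹ s⁻¹, Ea = 49.0 kJ mol⁻¹)
    2 D → Z (k = 0.120 M⁻¹ s⁻¹, Ea = 39.0 kJ mol⁻¹)
    (constants at 0 °C)

In this flask, D went to J 4.1 times as fast as to Z at 1.57 min and 120 times as fast at 40.0 min, where my ρ gives 107 from Q at 16.9% and D, the limiting reagent, at 0.478% of its charge. For the neighbouring flask with 0.410 equiv of D, the same ρ in the integrated form gives 38.1%, and that flask stood at 38.4%.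

(The readings were computed with made-up constants; noise was put on by code.)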